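**Retrosynthetic overview**
1. Target 20 ⇐ 13-desmethyl pentacycle 18 (C13 methylation on the convex face) ⇐ N-(4-chlorobutyl) keto-lactone 14 by intramolecular Wittig closure of ring C (azepine, C8=C9); the N4–C5 bond is made at the outset by N-alkylation of pyrrole.
2. 14 ⇐ butenolide ketone 13 by Friedel–Crafts conjugate addition of pyrrole C1 to C12 (closes carbocycle B, cis-fused).
3. Key C–O disconnection: ring D of 13 ⇐ lactone C14–O bond, closed by an isomerising lactonisation of syn-aldol 11 (C10/C11 from an Ipc2B aldol of ketone 9 with ethyl 4-oxobut-2-enoate).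
4. Ring E (pendant lactone) ⇐ lactone C–O bond after carboxyl-directed reduction of keto acid 5, which comes from 1-(4-chlorobutyl)pyrrole and (R)-methylsuccinic anhydride.
5. Ring order: A (pyrrole, bought) → E → D → B → C; C13 methyl last.

Assumption: atoms are numbered as in tuberostemonine (pyrrole N4, C3, C2, C1, C9a; azepine C5–C9; carbocycle C9–C12; fused lactone C11–O–C14(=O)–C13–C12; pendant lactone C18–C21 on C3 with methyl on C20; ethyl on C10).

**Step 1**
Reactants: 1 pyrrole; 2 1-bromo-4-chlorobutane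
Product: 3 1-(4-chlorobutyl)-1H-pyrrole
Conditions: KOH, DMSO, 20 °C
Reagents that add atoms: 1-bromo-4-chlorobutane, ClCCCCBr
Why: SN2 N-alkylation of the pyrrolide anion, in which the bromide end reacts and the primary chloride is kept as the handle for ring C; no stereocentre is formed.

**Step 2**
Reactants: 3 1-(4-chlorobutyl)-1H-pyrrole; 4 (R)-methylsuccinic anhydride
Product: 5 (2R)-4-[1-(4-chlorobutyl)-1H-pyrrol-2-yl]-2-methyl-4-oxobutanoic acid
Conditions: AlCl3, CH2Cl2, −20 → 0 °C; 1 M HCl
Reagents that add atoms: (R)-methylsuccinic anhydride, O=C1C[C@@H](C)C(=O)O1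
Why: Friedel–Crafts acylation, α-selective on the N-alkylpyrrole, with the anhydride opened at its less hindered carbonyl (remote from the methyl group), so the C20 stereocentre is carried over unchanged from 4.

**Step 3**
Reactants: 5 (2R)-4-[1-(4-chlorobutyl)-1H-pyrrol-2-yl]-2-methyl-4-oxobutanoic acid
Product: 7 (3R,5R)-5-[1-(4-chlorobutyl)-1H-pyrrol-2-yl]-3-methyloxolan-2-one, via hydroxy acid 6 (not isolated)
Conditions: Ipc2BH (enantiomer chosen to give the required C18 configuration), THF, −20 → 25 °C; then H2O, pH 5, 25 °C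
Reagents that add atoms: none
Why: Carboxyl-directed asymmetric reduction with diisopinocampheylborane (the acid binds boron and hydride is delivered intramolecularly) sets C18 under reagent control (the sense on this pyrrolyl ketone is to be established on the first run), and spontaneous γ-lactonisation then closes ring E through a C–O bond as the cis (R,R) lactone.

**Step 4**
Reactants: 7 (3R,5R)-5-[1-(4-chlorobutyl)-1H-pyrrol-2-yl]-3-methyloxolan-2-one; 8 butanoic anhydride
Product: 9 (3R,5R)-5-[5-butanoyl-1-(4-chlorobutyl)-1H-pyrrol-2-yl]-3-methyloxolan-2-one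
Conditions: (PrCO)2O, Sc(OTf)3 (5 mol%), MeNO2, 0 °C
Reagents that add atoms: butanoic anhydride, CCCC(=O)OC(=O)CCC
Why: Friedel–Crafts acylation at the only free α-position (C9a) of the electron-rich 1,2-dialkylpyrrole under mild triflate catalysis that leaves the pyrrolylic lactone intact; no stereocentre is formed.

**Step 5**
Reactants: 9 (3R,5R)-5-[5-butanoyl-1-(4-chlorobutyl)-1H-pyrrol-2-yl]-3-methyloxolan-2-one; 10 ethyl (2E)-4-oxobut-2-enoate
Product: 11 ethyl (2E,4S,5R)-5-{[1-(4-chlorobutyl)-5-[(2R,4R)-4-methyl-5-oxooxolan-2-yl]-1H-pyrrol-2-yl]carbonyl}-4-hydroxyhept-2-enoate (10,11-syn aldol)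
Conditions: (+)-Ipc2BOTf, i-Pr2NEt, CH2Cl2, −78 °C; 10, −78 → −20 °C; MeOH, pH 7 buffer, H2O2, 0 °C
Reagents that add atoms: ethyl (2E)-4-oxobut-2-enoate, CCOC(=O)/C=C/C=O
Why: Paterson boron aldol reaction, in which Z-selective enolisation by Ipc2BOTf and a closed chair transition state give the 10,11-syn diad, with the Ipc ligands fixing the absolute sense (the antipodal triflate is taken if induction on this ketone proves opposite) and overriding the remote lactone stereocentres.

**Step 6**
Reactants: 11 ethyl (2E,4S,5R)-5-{[1-(4-chlorobutyl)-5-[(2R,4R)-4-methyl-5-oxooxolan-2-yl]-1H-pyrrol-2-yl]carbonyl}-4-hydroxyhept-2-enoate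
Product: 13 (3R,5R)-5-{1-(4-chlorobutyl)-5-[(2R)-2-[(2S)-5-oxo-2,5-dihydrofuran-2-yl]butanoyl]-1H-pyrrol-2-yl}-3-methyloxolan-2-one (butenolide ketone), via Z-hydroxy ester 12 (not isolated)
Conditions: (4-MeOC6H4S)2 (10 mol%), PPTS (10 mol%), PhMe, 390 nm LEDs, 30 °C
Reagents that add atoms: none
Why: Proposed new method: arylthiyl radicals from visible-light homolysis of the disulfide add reversibly to C12 of the E-enoate (giving the ester-stabilised C13 radical), so rotation and β-scission keep E and Z isomers in equilibrium while only the Z isomer 12 is drained irreversibly by PPTS-catalysed transesterification of its C11 hydroxyl onto the ester, which closes ring D through the new C14–O bond with loss of ethanol and leaves C10 and C11 untouched; the closest known reactions are thiyl- or iodine-radical E/Z equilibration of enoates and the ultraviolet photoisomerisation–lactonisation of γ-hydroxy-E-enoates.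

**Step 7**
Reactants: 13 (3R,5R)-5-{1-(4-chlorobutyl)-5-[(2R)-2-[(2S)-5-oxo-2,5-dihydrofuran-2-yl]butanoyl]-1H-pyrrol-2-yl}-3-methyloxolan-2-one
Product: 14 tetracyclic keto-lactone: 1-(4-chlorobutyl)-6-ethyl-7-oxo-4,5,6,7-tetrahydroindole with a cis-fused γ-lactone across C4/C5 (O on C5; CH2C(=O) on C4) and the (2R,4R)-4-methyl-5-oxooxolan-2-yl group on C2; 10R,11S,12S
Conditions: Me2AlCl (3.5 equiv), CH2Cl2, −78 → 0 °C; 1 M HCl
Reagents that add atoms: none
Why: Intramolecular Friedel–Crafts (Michael-type) conjugate addition, 6-exo-trig, of pyrrole C1 to the Lewis-acid-activated butenolide, in which the ring-locked Z-alkene can be reached only from the face that carries the tether, so C12 is formed cis to the C11 oxygen (cis-fused lactone) and C10 and C11 are untouched.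

**Step 8**
Reactants: 14 tetracyclic keto-lactone; 15 triphenylphosphine
Product: 18 13-desmethyl pentacycle (the target without the C13 methyl group; all other stereocentres as in the target), via phosphonium chloride 16 (not isolated), via ylide 17 (not isolated)
Conditions: PPh3, NaI (20 mol%), MeCN, 85 °C; then KN(SiMe3)2 (1.0 equiv), THF, −78 → 25 °C
Reagents that add atoms: none
Why: Intramolecular Wittig olefination, in which the chloride is turned into the phosphonium salt under iodide catalysis and its ylide closes ring C on the C9 ketone, the ring fixing both position and geometry of the C8=C9 bond, while the ylide is too weak a base to enolise the ketone or the lactones.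

**Step 9**
Reactants: 18 13-desmethyl pentacycle; 19 iodomethane
Product: 20 target (10S,11R,12S,13R,18R,20R)
Conditions: LiN(i-Pr)2 (1.05 equiv), THF, −78 °C; MeI, −78 → −40 °C
Reagents that add atoms: iodomethane, CI
Why: Lactone enolate alkylation, in which kinetic deprotonation at the unhindered C13 methylene and methylation from the convex face of the cis-fused bicycle (anti to C1) set C13 as in the target, and any enolate of the pendant lactone is reprotonated to its cis form on quench.

**Compound list**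
1 | pyrrole | c1cc[nH]c1 | starting material
2 | 1-bromo-4-chlorobutane | ClCCCCBr | starting material
3 | 1-(4-chlorobutyl)-1H-pyrrole | ClCCCCn1cccc1 | intermediate
4 | (R)-methylsuccinic anhydride, (3R)-3-methyloxolane-2,5-dione | O=C1C[C@@H](C)C(=O)O1 | starting material
5 | (2R)-4-[1-(4-chlorobutyl)-1H-pyrrol-2-yl]-2-methyl-4-oxobutanoic acid | O=C(C[C@@H](C)C(=O)O)c1cccn1CCCCCl | intermediate
6 | (2R,4R)-4-[1-(4-chlorobutyl)-1H-pyrrol-2-yl]-4-hydroxy-2-methylbutanoic acid | ClCCCCn1cccc1[C@H](O)C[C@@H](C)C(=O)O | intermediate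
7 | (3R,5R)-5-[1-(4-chlorobutyl)-1H-pyrrol-2-yl]-3-methyloxolan-2-one | ClCCCCn1cccc1[C@H]2C[C@@H](C)C(=O)O2 | intermediate
8 | butanoic anhydride | CCCC(=O)OC(=O)CCC | starting material
9 | (3R,5R)-5-[5-butanoyl-1-(4-chlorobutyl)-1H-pyrrol-2-yl]-3-methyloxolan-2-one | CCCC(=O)c1ccc([C@H]2C[C@@H](C)C(=O)O2)n1CCCCCl | intermediate
10 | ethyl (2E)-4-oxobut-2-enoate | CCOC(=O)/C=C/C=O | starting material
11 | ethyl (2E,4S,5R)-5-{[1-(4-chlorobutyl)-5-[(2R,4R)-4-methyl-5-oxooxolan-2-yl]-1H-pyrrol-2-yl]carbonyl}-4-hydroxyhept-2-enoate | CC[C@H]([C@@H](O)/C=C/C(=O)OCC)C(=O)c1ccc([C@H]2C[C@@H](C)C(=O)O2)n1CCCCCl | intermediate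
12 | (2Z)-isomer of 11 | CC[C@H]([C@@H](O)/C=C\C(=O)OCC)C(=O)c1ccc([C@H]2C[C@@H](C)C(=O)O2)n1CCCCCl | intermediate
13 | (3R,5R)-5-{1-(4-chlorobutyl)-5-[(2R)-2-[(2S)-5-oxo-2,5-dihydrofuran-2-yl]butanoyl]-1H-pyrrol-2-yl}-3-methyloxolan-2-one | CC[C@H]([C@H]1OC(=O)C=C1)C(=O)c1ccc([C@H]2C[C@@H](C)C(=O)O2)n1CCCCCl | intermediate
14 | tetracyclic keto-lactone (10R,11S,12S): 1-(4-chlorobutyl)-6-ethyl-7-oxo-4,5,6,7-tetrahydroindole, cis-fused γ-lactone across C4/C5, (2R,4R)-4-methyl-5-oxooxolan-2-yl on C2 | CC[C@H]1C(=O)c2n(CCCCCl)c([C@H]3C[C@@H](C)C(=O)O3)cc2[C@H]2[C@@H]1OC(=O)C2 | intermediate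
15 | triphenylphosphine | c1ccc(cc1)P(c1ccccc1)c1ccccc1 | starting material
16 | phosphonium chloride of 14 (Ph3P+ in place of Cl) | CC[C@H]1C(=O)c2n(CCCC[P+](c3ccccc3)(c3ccccc3)c3ccccc3)c([C@H]3C[C@@H](C)C(=O)O3)cc2[C@H]2[C@@H]1OC(=O)C2.[Cl-] | intermediate
17 | phosphorus ylide from 16 | CC[C@H]1C(=O)c2n(CCCC=P(c3ccccc3)(c3ccccc3)c3ccccc3)c([C@H]3C[C@@H](C)C(=O)O3)cc2[C@H]2[C@@H]1OC(=O)C2 | intermediate
18 | 13-desmethyl pentacycle (target without the C13 methyl) | CC[C@H]1C2=CCCCn3c([C@H]4C[C@@H](C)C(=O)O4)cc(c32)[C@H]2[C@@H]1OC(=O)C2 | intermediate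
19 | iodomethane | CI | starting material
20 | target (10S,11R,12S,13R,18R,20R) | CC[C@H]1C2=CCCCn3c([C@H]4C[C@@H](C)C(=O)O4)cc(c32)[C@H]2[C@@H]1OC(=O)[C@@H]2C | target

**Totals**
Total steps: 9. Longest linear sequence: 9 (from pyrrole 1).

**Three steps most likely to fail, with fallbacks**

Step 6 (the proposed new lactonisation). The radical-chain equilibration may not feed the Z isomer fast enough, or thiyl radicals may attack elsewhere. The fallback is known chemistry and sets out from ketone 9. The same (+)-Ipc2BOTf aldol, now with acrolein, gives the vinyl carbinol F1. Acryloyl chloride (Et3N, DMAP cat., CH2Cl2, −20 °C) gives the acrylate F2. Ring-closing metathesis with the second-generation Grubbs catalyst (5 mol%, CH2Cl2, 40 °C) then closes the butenolide and comes back to the route at 13.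

Step 7 (Friedel–Crafts conjugate addition on the acylpyrrole). C1 of a 2-acylpyrrole is a weak nucleophile, the Lewis acid also binds the ketone, and acid-induced loss of the β-acyloxy group could erode C10/C11. The fallback removes the deactivating ketone before the ring closure and sets out from aldol 11. Et3SiCl/imidazole gives the triethylsilyl ether F3. PPh3/NaI (cat.) in MeCN gives the phosphonium chloride F4, and KN(SiMe3)2 gives the ylide F5, which closes to the azepine silyl ether F6 (the β-silyloxy ketone tolerates the ylide). HF·pyridine liberates the azepine carbinol F7. Irradiation at 300 nm (the known photoisomerisation–lactonisation) passes through the Z-ester F8 to the azepine butenolide F9. The now electron-rich 2-vinylpyrrole cyclises with Sc(OTf)3 (10 mol%) buffered with 2,6-di-tert-butylpyridine (CH2Cl2, 0 °C), and the route is rejoined at 18.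

Step 8 (intramolecular Wittig). The ylide may act as a base on the β-acyloxy ketone (β-elimination, then aromatisation to a 7-hydroxyindole), and closure of the seven-membered ring on a hindered, electron-rich ketone may be slow. The fallback avoids a basic carbanion and sets out from 14. NaI in acetone gives the iodide F10. A Barbier cyclisation with SmI2 (2.5 equiv, NiI2 cat., THF, −78 °C) gives the tertiary carbinol F11. Syn-dehydration with the Burgess reagent (PhMe, 50 °C) into the less hindered C8 methylene rejoins the route at 18.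

**Further compounds**
F1 | step 6 | (3R,5R)-5-{1-(4-chlorobutyl)-5-[(2R,3S)-2-ethyl-3-hydroxypent-4-enoyl]-1H-pyrrol-2-yl}-3-methyloxolan-2-one | CC[C@H]([C@@H](O)C=C)C(=O)c1ccc([C@H]2C[C@@H](C)C(=O)O2)n1CCCCCl
F2 | step 6 | acrylate of F1: (3S,4R)-4-{[1-(4-chlorobutyl)-5-[(2R,4R)-4-methyl-5-oxooxolan-2-yl]-1H-pyrrol-2-yl]carbonyl}hex-1-en-3-yl prop-2-enoate | CC[C@H]([C@@H](OC(=O)C=C)C=C)C(=O)c1ccc([C@H]2C[C@@H](C)C(=O)O2)n1CCCCCl
F3 | step 7 | triethylsilyl ether of 11 | CC[C@H]([C@@H](O[Si](CC)(CC)CC)/C=C/C(=O)OCC)C(=O)c1ccc([C@H]2C[C@@H](C)C(=O)O2)n1CCCCCl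
F4 | step 7 | phosphonium chloride of F3 (Ph3P+ in place of Cl) | CC[C@H]([C@@H](O[Si](CC)(CC)CC)/C=C/C(=O)OCC)C(=O)c1ccc([C@H]2C[C@@H](C)C(=O)O2)n1CCCC[P+](c1ccccc1)(c1ccccc1)c1ccccc1.[Cl-]
F5 | step 7 | phosphorus ylide from F4 | CC[C@H]([C@@H](O[Si](CC)(CC)CC)/C=C/C(=O)OCC)C(=O)c1ccc([C@H]2C[C@@H](C)C(=O)O2)n1CCCC=P(c1ccccc1)(c1ccccc1)c1ccccc1
F6 | step 7 | azepine silyl ether: 6,7-dihydro-5H-pyrrolo[1,2-a]azepine from Wittig closure of F5 (C9 bears the C10 side chain; silyl ether and E-enoate retained) | CC[C@H]([C@@H](O[Si](CC)(CC)CC)/C=C/C(=O)OCC)C1=CCCCn2c1ccc2[C@H]1C[C@@H](C)C(=O)O1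
F7 | step 7 | azepine carbinol (F6 without the silyl group) | CC[C@H]([C@@H](O)/C=C/C(=O)OCC)C1=CCCCn2c1ccc2[C@H]1C[C@@H](C)C(=O)O1
F8 | step 7 | (2Z)-isomer of F7 | CC[C@H]([C@@H](O)/C=C\C(=O)OCC)C1=CCCCn2c1ccc2[C@H]1C[C@@H](C)C(=O)O1
F9 | step 7 | azepine butenolide (ring D closed; ring B still open) | CC[C@H]([C@H]1OC(=O)C=C1)C1=CCCCn2c1ccc2[C@H]1C[C@@H](C)C(=O)O1
F10 | step 8 | iodide analogue of 14 (I in place of Cl) | CC[C@H]1C(=O)c2n(CCCCI)c([C@H]3C[C@@H](C)C(=O)O3)cc2[C@H]2[C@@H]1OC(=O)C2
F11 | step 8 | tertiary carbinol from Barbier closure of ring C (C9–OH; both C9 epimers) | CC[C@H]1C2(O)CCCCn3c([C@H]4C[C@@H](C)C(=O)O4)cc(c32)[C@H]2[C@@H]1OC(=O)C2
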